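All runs are simulated for an exercise, and the scatter is random.

- The reading at 2.5 h rests first on a charge ratio: c(reagent in the second phase)/c(substrate) = 1.10 for the flask. This cover, reagent charged per substrate charged, tells how much substrate can react.
- With one reagent consumed per substrate, a cover below one makes the reagent the limiting reagent, and at least one minus the cover stays as substrate.
- Oak has a cover of 0.503, so 49.7 % should stay; its reading at 90.0 min is 50.0 %.
- Alder has a cover of 0.782. Its substrate reading at 90.0 min stands 6 percentage points above that floor.
- The flask's cover is more than one, so its substrate can react through.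
- One number is not enough, since target also falls late. In ash, target drops from 52.1 % to 45.2 % while substrate reads 2.0 % and then 1.1 %.
- The last ash readings put 45.7 % of reacted substrate as target. Taking alder's gap as the flask's unreacted part, this reckoning gives 43.0 %.

| flask | substrate | reagent in the second phase | remark | time | volume of the second phase over the first |
|---|---|---|---|---|---|
| alder | 45 mM | 35.2 mM | run made earlier |  |  |
| oak | 70 mM | 35.2 mM | run made earlier |  |  |
| ash | 32 mM | 70 mM | run made earlier |  |  |
| flask | 32 mM | 35.2 mM |  | 2.5 h | 1.0 |

| run | time / min | target / % | substrate / % |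
|---|---|---|---|
| alder | 8.00 | 11.9 | 85.5 |
| alder | 12.0 | 18.8 | 78.1 |
| alder | 15.0 | 20.7 | 73.5 |
| alder | 25.0 | 30.4 | 59.7 |
| alder | 40.0 | 33.6 | 46.0 |
| alder | 60.0 | 32.6 | 34.8 |
| alder | 90.0 | 34.2 | 27.8 |
| oak | 8.00 | 11.0 | 89.3 |
| oak | 12.0 | 13.3 | 84.7 |
| oak | 15.0 | 18.0 | 80.7 |
| oak | 25.0 | 21.5 | 69.7 |
| oak | 40.0 | 22.8 | 60.6 |
| oak | 60.0 | 25.5 | 56.6 |
| oak | 90.0 | 23.8 | 50.0 |
| ash | 8.00 | 25.9 | 71.9 |
| ash | 15.0 | 46.1 | 44.2 |
| ash | 25.0 | 55.3 | 20.8 |
| ash | 50.0 | 52.1 | 2.0 |
| ash | 90.0 | 45.2 | 1.1 |

(scatter of a reading: 1 percentage point)

- in the second phase: reagent in the second phase; everything else is in the first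
- charges count per volume of the first phase; a concentration in a rate is the amount of a species over the volume of its own phase; every rate counts per litre of the first phase
- what may be going on: target <-> isomer of the product; substrate + reagent in the reaction phase -> target; reagent in the reaction phase <-> reagent in the second phase
- the earlier runs hold the two phases in the same ratio of volumes as the flask asked about

- how much target there is at 2.5 h, in percent of the substrate charged
- the change that raises the amount of target at 2.5 h, in percent of the substrate charged most ("none" if none brings more than 2 percentage points) (delta / gamma / none)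
- amount of target at 2.5 h, in percent of the substrate charged, after delta

- The forecast reads “the reagent is consumed 1:1” and gives 43.2 %, none for the best change, and 45 % after delta.
- The flask gives 42.2 % and none. Delta adds 1.4 points, less than the 2 points margin, and reaches 43.5 %; gamma adds 0.24 points.

    target ⇌ isomer of the product (K = 1.30, k = 0.0327 min⁻¹)
    substrate + reagent in the reaction phase → target (k = 5.34 M⁻¹ min⁻¹)
    reagent in the reaction phase ⇌ reagent in the second phase, rate k3*([reagent in the reaction phase] - [reagent in the second phase]/K3) per volume of the first phase (partition coefficient = 0.979, kL = 0.0484 min⁻¹)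

- Without the passing of target into isomer of the product, both ways, the flask holds 94.8 % of target against 42.2 %. The flask's cover of 1.10 sets no floor on its substrate, which stands at 5.2 % at 2.50 h and at 0 % at 25.0 h. The neighbour charged with 130 mM of substrate has a cover of 0.271, so 72.9 % should stay, and that flask holds 73 % of its substrate at 2.50 h.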